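**Plan**
1. Retrosynthesis: cut C12–C13 (butenolide joined last by Negishi coupling), then C4–C18 (methyl by enolate alkylation), then the C1–C10 bond of ring A, then C3–C4 (aldol), C4–C5 and C9–C11 (two enolate alkylations on a ring-B cyclohexenone).
2. Enabling feature: the C19 carboxyl on C4 of ring A and the C20 methyl on C10. With C3=C4 and C1=C2 unsaturation the carboxyl makes C1 the δ-acceptor carbon of a penta-2,4-dienoate; C20 drawn as an exocyclic methylene on ring B gives the tertiary C10 radical by hydrogen-atom transfer. Their union is a 6-endo closure of ring A.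
3. Forward order: ring B first (from (R)-cyclohex-3-ene-1-carboxylic acid), arms at C9 and C5, methylenation, dienoate, ring A by the radical closure, C4 methylation, hydrogenation, side-chain coupling, deprotection.
4. Stereochemistry: C8 from the chiral pool; C9 and C5 by thermodynamic (all-equatorial) control relative to C8; C10 and the trans ring fusion in the key step; C4 by methylation anti to the axial C20 methyl.
5. Helpers: the C2=C3 double bond (hydrogenated in step 15), TBS on O17, benzyl on O12, tert-butyl ester on C19.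

Key step: step 13

Remark: labdane numbering is used for all intermediates, ring-B precursors included (C20 on C10, C18/C19 on C4, C17 on C8, C11–C12 on C9). TBS = tert-butyl(dimethyl)silyl. Compounds 1, 7, 10, 17 and 29 are taken as commercially available.

**Step 1**
Reactants: 1 (R)-cyclohex-3-ene-1-carboxylic acid
Product: 2 (1R,4R,5R)-4-iodo-6-oxabicyclo[3.2.1]octan-7-one
Conditions: I2, KI, NaHCO3, H2O, rt, dark
Reagents that add atoms: iodine, II
Why: Iodolactonisation: the carboxylate opens the iodonium ion at the nearer alkene carbon (C10) from its own face to give the γ-lactone with iodine trans at C5, so the C8 centre fixes where ring B is functionalised.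

**Step 2**
Reactants: 2 iodolactone
Product: 3 (1R,5R)-6-oxabicyclo[3.2.1]oct-3-en-7-one
Conditions: DBU, toluene, reflux
Reagents that add atoms: none
Why: E2 elimination can only use the antiperiplanar hydrogen on C6 (the C10 hydrogen is syn to iodine), which gives the allylic lactone.

**Step 3**
Reactants: 3 unsaturated lactone
Product: 4 (1R,5R)-5-(hydroxymethyl)cyclohex-2-en-1-ol
Conditions: LiAlH4, THF, 0 °C; aqueous NaOH work-up
Reagents that add atoms: none
Why: Hydride reduction of the lactone gives the cis diol and leaves the isolated alkene and both stereocentres untouched.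

**Step 4**
Reactants: 4 diol
Product: 5 (1R,5R)-5-{[TBS]oxymethyl}cyclohex-2-en-1-ol
Conditions: TBSCl (1.05 equiv), imidazole, CH2Cl2, 0 °C
Reagents that add atoms: tert-butyl(dimethyl)silyl chloride, CC(C)(C)[Si](C)(C)Cl
Why: Silylation is selective for the primary over the secondary allylic hydroxyl.

**Step 5**
Reactants: 5 allylic alcohol
Product: 6 (5R)-5-{[TBS]oxymethyl}cyclohex-2-en-1-one
Conditions: activated MnO2, CH2Cl2, rt
Reagents that add atoms: none
Why: Allylic oxidation with MnO2 places the carbonyl at C10 with C5=C6 unsaturation, which allows regiocontrolled alkylation on both sides of the ketone.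

**Step 6**
Reactants: 6 enone; 7 methyl bromoacetate
Product: 9 methyl 2-[(1S,6R)-6-{[TBS]oxymethyl}-2-oxocyclohex-3-en-1-yl]acetate, via lithium dienolate 8 (not isolated)
Conditions: LiN(i-Pr)2, THF, −78 °C; then 7, DMPU, −78 to −30 °C
Reagents that add atoms: none
Why: Kinetic deprotonation of the enone takes the α′ hydrogen at C9 and the enolate alkylation should occur anti to the C8 substituent (trans 8,9), a centre that is also corrected by the equilibration in step 7.

**Step 7**
Reactants: 9 alkylated enone; 10 tert-butyl bromoacetate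
Product: 13 methyl 2-[(1S,3S,6R)-3-(2-tert-butoxy-2-oxoethyl)-6-{[TBS]oxymethyl}-2-oxocyclohexyl]acetate, via lithium enolate 11 (not isolated), via 2,6-trans epimer 12 (not isolated)
Conditions: LiBH(s-Bu)3, THF, −78 °C; then 10, DMPU, −78 to 0 °C; then DBU (0.3 equiv), CH2Cl2, rt
Reagents that add atoms: none
Why: Conjugate reduction of the β-unsubstituted enone gives the C5 enolate regiospecifically for reductive alkylation, and base epimerisation α to the ketone should funnel the C5/C9 epimers into the all-equatorial isomer anchored by the non-epimerisable C8.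

**Step 8**
Reactants: 13 keto diester
Product: 14 methyl 2-[(1S,3S,6R)-3-(2-tert-butoxy-2-oxoethyl)-6-{[TBS]oxymethyl}-2-methylidenecyclohexyl]acetate
Conditions: Zn, CH2Br2, TiCl4, THF/CH2Cl2, 0 °C to rt
Reagents that add atoms: dibromomethane, BrCBr
Why: Lombardo methylenation converts hindered, epimerisable ketones to exocyclic alkenes under non-basic conditions and tolerates both esters.

**Step 9**
Reactants: 14 methylene diester
Product: 15 tert-butyl 2-[(1S,3S,4R)-3-(2-hydroxyethyl)-4-{[TBS]oxymethyl}-2-methylidenecyclohexyl]acetate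
Conditions: LiBH4, THF, MeOH (1 equiv), 0 °C to rt
Reagents that add atoms: none
Why: LiBH4 reduces the unhindered methyl ester and should leave the tert-butyl ester and the alkene alone.

**Step 10**
Reactants: 15 alcohol
Product: 16 tert-butyl 2-[(1S,3S,4R)-3-[2-(benzyloxy)ethyl]-4-{[TBS]oxymethyl}-2-methylidenecyclohexyl]acetate
Conditions: NaH, BnBr, Bu4NI (cat.), THF, 0 °C to rt
Reagents that add atoms: benzyl bromide, BrCc1ccccc1
Why: Williamson benzylation gives an O12 ether that survives the enolate and radical steps and is removed during the later hydrogenation.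

**Step 11**
Reactants: 16 benzyl ether; 17 acrolein
Product: 19 tert-butyl 2-[(1S,3S,4R)-3-[2-(benzyloxy)ethyl]-4-{[TBS]oxymethyl}-2-methylidenecyclohexyl]-3-hydroxypent-4-enoate (diastereomer mixture at C3/C4), via lithium ester enolate 18 (not isolated)
Conditions: LiN(i-Pr)2, THF, −78 °C; then 17, −78 °C; then H2O
Reagents that add atoms: none
Why: The lithium enolate of the tert-butyl ester should add 1,2 to acrolein (aldol addition); the two new stereocentres are removed in step 12.

**Step 12**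
Reactants: 19 aldol adduct
Product: 21 tert-butyl (2E)-2-[(1R,3S,4R)-3-[2-(benzyloxy)ethyl]-4-{[TBS]oxymethyl}-2-methylidenecyclohexyl]penta-2,4-dienoate, via allylic mesylate 20 (not isolated)
Conditions: MsCl, Et3N, CH2Cl2, 0 °C; then DBU, 0 °C to rt
Reagents that add atoms: none
Why: Mesylation and E1cB elimination should give the conjugated dienoate in its preferred (E) geometry, with the vinyl group cis to C5 as the cyclisation requires.

**Step 13**
Reactants: 21 (E)-dienoate
Product: 24 tert-butyl 12-(benzyloxy)-17-[TBS]oxy-13,14,15,16,18-pentanorlabd-3-en-19-oate (5αH,8βH,9αH,10β-methyl), via tertiary C10 radical 22 (not isolated), via deconjugated ester 23 (not isolated)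
Conditions: Fe(acac)3 (30 mol %), PhSiH3 (slow addition), EtOH/(CH2OH)2 5:1, 0.01 M, 60 °C; then DBU, CH2Cl2, rt
Reagents that add atoms: none
Why: Proposed new method: an iron hydride generated from Fe(acac)3 and PhSiH3 should transfer a hydrogen atom to C20 of the exocyclic methylene, the tertiary C10 radical 22 should add to C1, the unsubstituted δ-terminus of the (E)-penta-2,4-dienoate, and the ester-stabilised allyl radical (C2–C3–C4) should be reduced by divalent iron and protonated by ethanol, after which DBU moves the double bond into conjugation (23 to 24). The closest known reaction type is the iron-hydride reductive olefin coupling (hydrogen-atom-transfer Giese cyclisation) of 1,1-disubstituted alkenes onto enones and acrylates, together with the 1,6-addition of alkyl radicals to dienoates; the intramolecular vinylogous combination is the untested part. Ring A closes in the 6-endo-trig mode on C1=C2, since attack at C2 (5-exo) would leave an unstabilised primary radical whereas attack at C1 gives a delocalised one. The one new stereocentre, C10, is controlled by the ring-B chair with its C5, C8 and C9 substituents equatorial: C1 should bond to the planar radical in the equatorial direction, anti to the vicinal C4 and C11 groups, so that C20 becomes axial and the ring fusion trans, as in the second ring closure of radical polyene cyclisations. The step needs chemoselective hydrogen-atom transfer to the electron-rich methylene and not to the dienoate, which the 1,1-dialkyl substitution, slow silane addition and high dilution should favour, and it needs the (E) geometry at C3=C4 that holds C2 cis to C5. The C4 epimers and double-bond isomers of the first-formed product all converge on 24 and on one dienolate in step 14.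

**Step 14**
Reactants: 24 conjugated ester
Product: 26 tert-butyl (4S)-12-(benzyloxy)-17-[TBS]oxy-13,14,15,16-tetranorlabd-2-en-19-oate, via lithium dienolate 25 (not isolated)
Conditions: LiN(i-Pr)2, HMPA, THF, −78 °C; then MeI, −78 to −40 °C
Reagents that add atoms: iodomethane, CI
Why: γ-Deprotonation at C2 and α-methylation of the extended enolate (deconjugative alkylation) should occur on the α-face of C4, anti to the axial C20 methyl, placing the new methyl equatorial (C18) and the ester axial (C19).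

**Step 15**
Reactants: 26 methylated ester
Product: 27 tert-butyl 12-hydroxy-17-[TBS]oxy-13,14,15,16-tetranorlabdan-19-oate
Conditions: H2 (1 atm), Pd/C, EtOAc/EtOH, rt
Reagents that add atoms: none
Why: Catalytic hydrogenation saturates the helper C2=C3 bond and hydrogenolyses the benzyl ether in the same operation without touching a stereocentre.

**Step 16**
Reactants: 27 primary alcohol
Product: 28 tert-butyl 12-iodo-17-[TBS]oxy-13,14,15,16-tetranorlabdan-19-oate
Conditions: I2, PPh3, imidazole, CH2Cl2, 0 °C to rt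
Reagents that add atoms: iodine, II
Why: Appel-type iodination converts the unhindered primary alcohol into the iodide.

**Step 17**
Reactants: 28 iodide; 29 3-bromofuran-2(5H)-one
Product: 31 tert-butyl 17-[TBS]oxylabd-13-en-16,15-olid-19-oate, via alkylzinc iodide 30 (not isolated)
Conditions: Zn dust (activated), LiCl, THF, 40 °C; then 29, Pd2(dba)3 (2.5 mol %), SPhos (10 mol %), THF, rt to 45 °C
Reagents that add atoms: none
Why: Zinc insertion under Knochel conditions and Negishi coupling under zerovalent palladium catalysis, as known for alkylzinc reagents and α-haloenones, should join C12 to the α-carbon of the butenolide.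

**Step 18**
Reactants: 31 protected butenolide
Product: 32 (1S,4aR,5S,6R,8aR)-6-(hydroxymethyl)-1,4a-dimethyl-5-[2-(2-oxo-2,5-dihydrofuran-3-yl)ethyl]decahydronaphthalene-1-carboxylic acid
Conditions: CF3CO2H/CH2Cl2/H2O 10:10:1, 0 °C to rt; aqueous NaHCO3, then pH 3
Reagents that add atoms: none
Why: Acidolysis should remove the tert-butyl ester (through the tert-butyl cation, so hindrance at C4 does not matter) and the primary silyl ether together, under conditions the butenolide tolerates.

**Compound list**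
1 | (R)-cyclohex-3-ene-1-carboxylic acid | OC(=O)[C@H]1CC=CCC1 | starting material
2 | (1R,4R,5R)-4-iodo-6-oxabicyclo[3.2.1]octan-7-one | O=C1O[C@@H]2C[C@H]1CC[C@H]2I | intermediate
3 | (1R,5R)-6-oxabicyclo[3.2.1]oct-3-en-7-one | O=C1O[C@@H]2C[C@H]1CC=C2 | intermediate
4 | (1R,5R)-5-(hydroxymethyl)cyclohex-2-en-1-ol | OC[C@H]1C[C@@H](O)C=CC1 | intermediate
5 | (1R,5R)-5-{[TBS]oxymethyl}cyclohex-2-en-1-ol | CC(C)(C)[Si](C)(C)OC[C@H]1C[C@@H](O)C=CC1 | intermediate
6 | (5R)-5-{[TBS]oxymethyl}cyclohex-2-en-1-one | CC(C)(C)[Si](C)(C)OC[C@H]1CC(=O)C=CC1 | intermediate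
7 | methyl bromoacetate | COC(=O)CBr | starting material
8 | lithium (3R)-3-{[TBS]oxymethyl}cyclohexa-1,5-dien-1-olate | [Li]OC1=C[C@H](CO[Si](C)(C)C(C)(C)C)CC=C1 | intermediate
9 | methyl 2-[(1S,6R)-6-{[TBS]oxymethyl}-2-oxocyclohex-3-en-1-yl]acetate | COC(=O)C[C@H]1[C@H](CO[Si](C)(C)C(C)(C)C)CC=CC1=O | intermediate
10 | tert-butyl bromoacetate | CC(C)(C)OC(=O)CBr | starting material
11 | lithium (5R,6S)-6-(2-methoxy-2-oxoethyl)-5-{[TBS]oxymethyl}cyclohex-1-en-1-olate | [Li]OC1=CCC[C@@H](CO[Si](C)(C)C(C)(C)C)[C@@H]1CC(=O)OC | intermediate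
12 | methyl 2-[(1S,3R,6R)-3-(2-tert-butoxy-2-oxoethyl)-6-{[TBS]oxymethyl}-2-oxocyclohexyl]acetate | O=C1[C@@H](CC(=O)OC(C)(C)C)CC[C@@H](CO[Si](C)(C)C(C)(C)C)[C@@H]1CC(=O)OC | intermediate
13 | methyl 2-[(1S,3S,6R)-3-(2-tert-butoxy-2-oxoethyl)-6-{[TBS]oxymethyl}-2-oxocyclohexyl]acetate | O=C1[C@H](CC(=O)OC(C)(C)C)CC[C@@H](CO[Si](C)(C)C(C)(C)C)[C@@H]1CC(=O)OC | intermediate
14 | methyl 2-[(1S,3S,6R)-3-(2-tert-butoxy-2-oxoethyl)-6-{[TBS]oxymethyl}-2-methylidenecyclohexyl]acetate | C=C1[C@H](CC(=O)OC(C)(C)C)CC[C@@H](CO[Si](C)(C)C(C)(C)C)[C@@H]1CC(=O)OC | intermediate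
15 | tert-butyl 2-[(1S,3S,4R)-3-(2-hydroxyethyl)-4-{[TBS]oxymethyl}-2-methylidenecyclohexyl]acetate | C=C1[C@H](CC(=O)OC(C)(C)C)CC[C@@H](CO[Si](C)(C)C(C)(C)C)[C@@H]1CCO | intermediate
16 | tert-butyl 2-[(1S,3S,4R)-3-[2-(benzyloxy)ethyl]-4-{[TBS]oxymethyl}-2-methylidenecyclohexyl]acetate | C=C1[C@H](CC(=O)OC(C)(C)C)CC[C@@H](CO[Si](C)(C)C(C)(C)C)[C@@H]1CCOCc1ccccc1 | intermediate
17 | acrolein | C=CC=O | starting material
18 | lithium enolate of 16 | C=C1[C@H](C=C(O[Li])OC(C)(C)C)CC[C@@H](CO[Si](C)(C)C(C)(C)C)[C@@H]1CCOCc1ccccc1 | intermediate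
19 | tert-butyl 2-[(1S,3S,4R)-3-[2-(benzyloxy)ethyl]-4-{[TBS]oxymethyl}-2-methylidenecyclohexyl]-3-hydroxypent-4-enoate (C3/C4 diastereomer mixture) | C=C1[C@H](C(C(O)C=C)C(=O)OC(C)(C)C)CC[C@@H](CO[Si](C)(C)C(C)(C)C)[C@@H]1CCOCc1ccccc1 | intermediate
20 | 3-methanesulfonate of 19 | C=C1[C@H](C(C(OS(C)(=O)=O)C=C)C(=O)OC(C)(C)C)CC[C@@H](CO[Si](C)(C)C(C)(C)C)[C@@H]1CCOCc1ccccc1 | intermediate
21 | tert-butyl (2E)-2-[(1R,3S,4R)-3-[2-(benzyloxy)ethyl]-4-{[TBS]oxymethyl}-2-methylidenecyclohexyl]penta-2,4-dienoate | C=C1[C@H](/C(C(=O)OC(C)(C)C)=C\C=C)CC[C@@H](CO[Si](C)(C)C(C)(C)C)[C@@H]1CCOCc1ccccc1 | intermediate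
22 | tertiary C10 radical from 21 (hydrogen added at C20) | C[C]1[C@H](/C(C(=O)OC(C)(C)C)=C\C=C)CC[C@@H](CO[Si](C)(C)C(C)(C)C)[C@@H]1CCOCc1ccccc1 | intermediate
23 | tert-butyl 12-(benzyloxy)-17-[TBS]oxy-13,14,15,16,18-pentanorlabd-2-en-19-oate (C4 epimers) | C[C@]12CC=CC(C(=O)OC(C)(C)C)[C@@H]1CC[C@@H](CO[Si](C)(C)C(C)(C)C)[C@@H]2CCOCc1ccccc1 | intermediate
24 | tert-butyl 12-(benzyloxy)-17-[TBS]oxy-13,14,15,16,18-pentanorlabd-3-en-19-oate (5αH,8βH,9αH,10β-methyl) | C[C@]12CCC=C(C(=O)OC(C)(C)C)[C@@H]1CC[C@@H](CO[Si](C)(C)C(C)(C)C)[C@@H]2CCOCc1ccccc1 | intermediate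
25 | lithium dienolate of 24 (C2=C3–C4=C19) | C[C@]12CC=CC(=C(O[Li])OC(C)(C)C)[C@@H]1CC[C@@H](CO[Si](C)(C)C(C)(C)C)[C@@H]2CCOCc1ccccc1 | intermediate
26 | tert-butyl (4S)-12-(benzyloxy)-17-[TBS]oxy-13,14,15,16-tetranorlabd-2-en-19-oate (4α-methyl, 4β-ester) | C[C@]12CC=C[C@](C)(C(=O)OC(C)(C)C)[C@@H]1CC[C@@H](CO[Si](C)(C)C(C)(C)C)[C@@H]2CCOCc1ccccc1 | intermediate
27 | tert-butyl 12-hydroxy-17-[TBS]oxy-13,14,15,16-tetranorlabdan-19-oate | C[C@]12CCC[C@](C)(C(=O)OC(C)(C)C)[C@@H]1CC[C@@H](CO[Si](C)(C)C(C)(C)C)[C@@H]2CCO | intermediate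
28 | tert-butyl 12-iodo-17-[TBS]oxy-13,14,15,16-tetranorlabdan-19-oate | C[C@]12CCC[C@](C)(C(=O)OC(C)(C)C)[C@@H]1CC[C@@H](CO[Si](C)(C)C(C)(C)C)[C@@H]2CCI | intermediate
29 | 3-bromofuran-2(5H)-one | O=C1OCC=C1Br | starting material
30 | 12-(iodozincio) derivative of 28 | C[C@]12CCC[C@](C)(C(=O)OC(C)(C)C)[C@@H]1CC[C@@H](CO[Si](C)(C)C(C)(C)C)[C@@H]2CC[Zn]I | intermediate
31 | tert-butyl 17-[TBS]oxylabd-13-en-16,15-olid-19-oate | C[C@]12CCC[C@](C)(C(=O)OC(C)(C)C)[C@@H]1CC[C@@H](CO[Si](C)(C)C(C)(C)C)[C@@H]2CCC1=CCOC1=O | intermediate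
32 | (1S,4aR,5S,6R,8aR)-6-(hydroxymethyl)-1,4a-dimethyl-5-[2-(2-oxo-2,5-dihydrofuran-3-yl)ethyl]decahydronaphthalene-1-carboxylic acid (17-hydroxylabd-13-en-16,15-olid-19-oic acid, 8βH) | C[C@]12CCC[C@](C)(C(=O)O)[C@@H]1CC[C@@H](CO)[C@@H]2CCC1=CCOC1=O | target

**Summary**
Total step count: 18. Longest linear sequence: 18 steps (1 to 32).

**Steps most likely to fail**

1. Step 13 (proposed method). The likely failure is hydrogen-atom transfer to the dienoate terminus outrunning transfer to the methylene, or a 6-endo closure through the rigid diene tether that is too slow, so that the C10 radical is simply reduced. The fallback uses known chemistry, sets out from 19 and comes back at 26. Oxidation of 19 with Dess–Martin periodinane gives tert-butyl 2-[(1S,3S,4R)-3-[2-(benzyloxy)ethyl]-4-{[TBS]oxymethyl}-2-methylidenecyclohexyl]-3-oxopent-4-enoate F1. The same Fe(acac)3/PhSiH3 conditions then close the C1–C10 bond by the established 6-endo reductive olefin coupling onto a vinyl ketone (tether carbon C4 now sp3), giving tert-butyl 12-(benzyloxy)-17-[TBS]oxy-3-oxo-13,14,15,16,18-pentanorlabdan-19-oate F2. C-Methylation with K2CO3/MeI, from the α-face as known for 3-oxo-4-carboalkoxy-10-methyl-trans-decalins, gives tert-butyl 12-(benzyloxy)-17-[TBS]oxy-3-oxo-13,14,15,16-tetranorlabdan-19-oate F3. KN(SiMe3)2/PhNTf2 gives tert-butyl 12-(benzyloxy)-17-[TBS]oxy-3-(trifluoromethanesulfonyloxy)-13,14,15,16-tetranorlabd-2-en-19-oate F4, and Pd(OAc)2/PPh3/HCO2H/Bu3N reduction of the triflate gives 26.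

2. Step 14. The likely failure is alkylation of the dienolate at the γ-carbon C2, or poor facial selectivity at C4 in the flattened ring. The fallback sets out from 24 and comes back at 27. Hydrogenation of C3=C4 over Pd/C poisoned with pyridine, which retains the benzyl ether, gives tert-butyl 12-(benzyloxy)-17-[TBS]oxy-13,14,15,16,18-pentanorlabdan-19-oate F5. Deprotonation with LiN(i-Pr)2 and methylation of this saturated ester enolate with MeI, the classical equatorial methylation of C4 esters in 10-methyl-trans-decalins, gives tert-butyl 12-(benzyloxy)-17-[TBS]oxy-13,14,15,16-tetranorlabdan-19-oate F6. Hydrogenolysis over Pd(OH)2/C then gives 27.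

3. Step 17. The likely failure is incomplete zinc insertion or protodezincation, and reduction or homocoupling of the bromobutenolide in place of cross-coupling. The fallback sets out from 28 and comes back at 31. Alkylation of the lithium enolate of 3-(phenylsulfanyl)oxolan-2-one (LiN(SiMe3)2, HMPA, THF) with 28 gives tert-butyl 13-(phenylsulfanyl)-17-[TBS]oxylabdan-16,15-olid-19-oate F7. Oxidation with mCPBA at −78 °C gives tert-butyl 13-(phenylsulfinyl)-17-[TBS]oxylabdan-16,15-olid-19-oate F8, and thermal syn-elimination (toluene, 110 °C) gives the endocyclic butenolide 31.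

**Further compounds**
F1 | step 13 | tert-butyl 2-[(1S,3S,4R)-3-[2-(benzyloxy)ethyl]-4-{[TBS]oxymethyl}-2-methylidenecyclohexyl]-3-oxopent-4-enoate | C=C1[C@H](C(C(=O)C=C)C(=O)OC(C)(C)C)CC[C@@H](CO[Si](C)(C)C(C)(C)C)[C@@H]1CCOCc1ccccc1
F2 | step 13 | tert-butyl 12-(benzyloxy)-17-[TBS]oxy-3-oxo-13,14,15,16,18-pentanorlabdan-19-oate | C[C@]12CCC(=O)C(C(=O)OC(C)(C)C)[C@@H]1CC[C@@H](CO[Si](C)(C)C(C)(C)C)[C@@H]2CCOCc1ccccc1
F3 | step 13 | tert-butyl 12-(benzyloxy)-17-[TBS]oxy-3-oxo-13,14,15,16-tetranorlabdan-19-oate | C[C@]12CCC(=O)[C@](C)(C(=O)OC(C)(C)C)[C@@H]1CC[C@@H](CO[Si](C)(C)C(C)(C)C)[C@@H]2CCOCc1ccccc1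
F4 | step 13 | tert-butyl 12-(benzyloxy)-17-[TBS]oxy-3-(trifluoromethanesulfonyloxy)-13,14,15,16-tetranorlabd-2-en-19-oate | C[C@]12CC=C(OS(=O)(=O)C(F)(F)F)[C@](C)(C(=O)OC(C)(C)C)[C@@H]1CC[C@@H](CO[Si](C)(C)C(C)(C)C)[C@@H]2CCOCc1ccccc1
F5 | step 14 | tert-butyl 12-(benzyloxy)-17-[TBS]oxy-13,14,15,16,18-pentanorlabdan-19-oate | C[C@]12CCCC(C(=O)OC(C)(C)C)[C@@H]1CC[C@@H](CO[Si](C)(C)C(C)(C)C)[C@@H]2CCOCc1ccccc1
F6 | step 14 | tert-butyl 12-(benzyloxy)-17-[TBS]oxy-13,14,15,16-tetranorlabdan-19-oate | C[C@]12CCC[C@](C)(C(=O)OC(C)(C)C)[C@@H]1CC[C@@H](CO[Si](C)(C)C(C)(C)C)[C@@H]2CCOCc1ccccc1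
F7 | step 17 | tert-butyl 13-(phenylsulfanyl)-17-[TBS]oxylabdan-16,15-olid-19-oate | C[C@]12CCC[C@](C)(C(=O)OC(C)(C)C)[C@@H]1CC[C@@H](CO[Si](C)(C)C(C)(C)C)[C@@H]2CCC1(Sc2ccccc2)CCOC1=O
F8 | step 17 | tert-butyl 13-(phenylsulfinyl)-17-[TBS]oxylabdan-16,15-olid-19-oate | C[C@]12CCC[C@](C)(C(=O)OC(C)(C)C)[C@@H]1CC[C@@H](CO[Si](C)(C)C(C)(C)C)[C@@H]2CCC1(S(=O)c2ccccc2)CCOC1=O
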